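**Strategy.** Both halves of the target carry the same (3R,4S)-3,4-dimethyl oxygen heterocycle. In the isochromanone half, the C1(=O)–O2 unit of the lactone ring (C1, O2, C3, C4, C4a, C8a) is read as carbon dioxide set between aromatic C8a and stereocentre C3. The key step takes an open-chain aryl bromide bearing a secondary tosylate, built from (2S,3S)-2,3-epoxybutane, and in one pot exchanges bromine for lithium, captures CO2 (C8a–C1) and closes the lactone by carboxylate SN2 with inversion (O2–C3). The lactone is used twice: acylated and reduced it becomes the electrophile, hydrolysed and decarboxylated the nucleophile. A chiral phosphoric acid joins them; a final formylation closes the quinone methide ring.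

Key step: step 4

Remark on numbering: ring atoms of both halves are numbered as in isochroman (C1, O2, C3, C4, C4a, C5 to C8, C8a).

Assumption: the sense of induction of the chiral phosphoric acid in step 9 cannot be predicted with certainty for this pair of partners; the enantiomer that favours the S epimer at the bridging carbon is to be used.

Step 1
Reactants: 1 1-bromo-3,5-dimethoxybenzene; 2 (2S,3S)-2,3-dimethyloxirane
Product: 4 (2S,3S)-3-(3,5-dimethoxyphenyl)butan-2-ol, via aryl Grignard reagent 3 (not isolated)
Conditions: Mg, THF, reflux; then CuI (10 mol %), 2, −30 °C → rt; aq. NH4Cl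
Reagents that add atoms: none
Why: Copper-catalysed SN2 opening of the epoxide by the aryl Grignard reagent should proceed with inversion at the attacked carbon (the two epoxide carbons are equivalent), so the (2S,3S)-epoxide should give only the (2S,3S) alcohol and thereby fix the later C4 stereocentre of both halves.

Step 2
Reactants: 4 (2S,3S)-3-(3,5-dimethoxyphenyl)butan-2-ol
Product: 5 (2S,3S)-3-(2,6-dibromo-3,5-dimethoxyphenyl)butan-2-ol
Conditions: NBS (2.05 equiv), MeCN, 0 °C → rt
Reagents that add atoms: N-bromosuccinimide, O=C1CCC(=O)N1Br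
Why: Electrophilic aromatic bromination should go to the two equivalent positions that are para to one methoxy group and ortho to the other, the position between the two methoxy groups being the least reactive.

Step 3
Reactants: 5 (2S,3S)-3-(2,6-dibromo-3,5-dimethoxyphenyl)butan-2-ol
Product: 8 (2S,3S)-3-(2-bromo-3,5-dimethoxy-6-methylphenyl)butan-2-yl 4-methylbenzenesulfonate, via dilithio intermediate 6 (not isolated), via lithium alkoxide 7 (not isolated)
Conditions: n-BuLi (2.05 equiv), THF, −78 °C; Me2SO4 (1.05 equiv), −78 °C; then TsCl (1.5 equiv), −78 → 0 °C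
Reagents that add atoms: dimethyl sulfate, COS(=O)(=O)OC; 4-methylbenzenesulfonyl chloride, Cc1ccc(cc1)S(=O)(=O)Cl
Why: Deprotonation followed by a single bromine–lithium exchange (the two bromines are equivalent and a second exchange on the aryllithium is disfavoured), C-methylation of the aryllithium, which is much faster than O-methylation of the lithium alkoxide at −78 °C, and O-sulfonylation of the alkoxide with retention at carbon should give the methylated bromo tosylate in one pot.

Step 4
Reactants: 8 (2S,3S)-3-(2-bromo-3,5-dimethoxy-6-methylphenyl)butan-2-yl 4-methylbenzenesulfonate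
Product: 11 (3R,4S)-6,8-dimethoxy-3,4,5-trimethylisochroman-1-one, via aryllithium 9 (not isolated), via lithium carboxylate 10 (not isolated)
Conditions: t-BuLi (2.1 equiv), THF, −100 °C; CO2 (dry gas), −100 → −78 °C; then DMPU, rt → 60 °C
Reagents that add atoms: carbon dioxide, O=C=O
Why: t-BuLi should exchange the aryl bromine at −100 °C faster than it attacks the arenesulfonate, the aryllithium then adds to CO2 to form the C8a–C1 bond, and on warming the lithium carboxylate displaces the tosylate to form the O2–C3 bond. The closest known reaction types are the carboxylation of an aryllithium and lactonisation by intramolecular alkylation of a carboxylate with a sulfonate, here run in one pot. The lactone ring closes in the 6-exo-tet mode. The new stereocentre C3 is set by stereospecific SN2 inversion of the (S)-tosylate to (R) while C4 is not touched, so the trans-(3R,4S) lactone follows from the trans-epoxide through two inversions. The step needs exchange to win over attack at sulfur or Parham-type C-alkylation to a four-membered ring (secured by the low temperature, the immediate CO2 quench and the slow closure of a benzocyclobutene at a secondary carbon) and substitution to win over elimination (secured by a weakly basic carboxylate held next to the leaving group). Retention is excluded because the sulfonate oxygen leaves with sulfur, so the ring oxygen can only come from CO2.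

Step 5
Reactants: 11 (3R,4S)-6,8-dimethoxy-3,4,5-trimethylisochroman-1-one
Product: 12 (3R,4S)-6,8-dihydroxy-3,4,5-trimethylisochroman-1-one
Conditions: BBr3 (4 equiv), CH2Cl2, −78 °C → rt; then H2O
Reagents that add atoms: none
Why: Lewis acid O-demethylation of the two aryl methyl ethers by BBr3 (the 8-methoxy group is assisted by chelation to the lactone carbonyl) should leave the lactone and both stereocentres untouched.

Step 6
Reactants: 12 (3R,4S)-6,8-dihydroxy-3,4,5-trimethylisochroman-1-one
Product: 13 (3R,4S)-7-acetyl-6,8-dihydroxy-3,4,5-trimethylisochroman-1-one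
Conditions: AcOH, BF3·OEt2, 90 °C; then H2O
Reagents that add atoms: acetic acid, CC(=O)O
Why: Friedel–Crafts (Nencki-type) C-acylation should occur at C7, the only unsubstituted ring position, which is ortho to both hydroxyl groups and meta to the lactone carbonyl.

Step 7
Reactants: 13 (3R,4S)-7-acetyl-6,8-dihydroxy-3,4,5-trimethylisochroman-1-one
Product: 14 (3R,4S)-6,8-dihydroxy-7-(1-hydroxyethyl)-3,4,5-trimethylisochroman-1-one (both carbinol epimers)
Conditions: NaBH4, THF/MeOH, 0 °C; pH 7 buffer
Reagents that add atoms: none
Why: Borohydride reduction of the aryl ketone should give the benzylic alcohol, whose configuration is irrelevant because both epimers lead to the same quinone methide in step 9.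

Step 8
Reactants: 12 (3R,4S)-6,8-dihydroxy-3,4,5-trimethylisochroman-1-one
Product: 15 (2R,3S)-3-(3,5-dihydroxy-2-methylphenyl)butan-2-ol
Conditions: KOH (aq., 2 M), 100 °C, N2; then H2SO4 to pH 4, 100 °C
Reagents that add atoms: none
Why: Saponification should open the lactone by acyl–oxygen cleavage (retention at C3, which becomes the (R)-carbinol), and the resulting 2,4-dihydroxybenzoic acid, an orsellinic acid analogue, should undergo protodecarboxylation by ipso protonation ortho and para to the hydroxyl groups.

Step 9
Reactants: 14 (3R,4S)-6,8-dihydroxy-7-(1-hydroxyethyl)-3,4,5-trimethylisochroman-1-one; 15 (2R,3S)-3-(3,5-dihydroxy-2-methylphenyl)butan-2-ol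
Product: 17 (3R,4S)-7-[(1S)-1-[2,6-dihydroxy-4-[(2S,3R)-3-hydroxybutan-2-yl]-3-methylphenyl]ethyl]-6,8-dihydroxy-3,4,5-trimethylisochroman-1-one, via ortho-quinone methide 16 (not isolated)
Conditions: 3,3′-bis(2,4,6-triisopropylphenyl)-1,1′-binaphthyl-2,2′-diyl hydrogen phosphate (10 mol %, one enantiomer, chosen for 17), 5 Å molecular sieves, CH2Cl2/toluene, 0 °C; 15 in excess
Reagents that add atoms: none
Why: Chiral phosphoric acid-catalysed dehydration of the ortho-hydroxybenzyl alcohol to ortho-quinone methide 16 and face-selective Friedel–Crafts addition of resorcinol 15 within the hydrogen-bonded complex should set the bridging stereocentre under catalyst control, with attack at the ring position between the two hydroxyl groups because the other free position is shielded by the neighbouring sec-alkyl chain.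

Step 10
Reactants: 17 (3R,4S)-7-[(1S)-1-[2,6-dihydroxy-4-[(2S,3R)-3-hydroxybutan-2-yl]-3-methylphenyl]ethyl]-6,8-dihydroxy-3,4,5-trimethylisochroman-1-one
Product: 19 dicitrinone H, (3R,4S)-7-[(1R)-1-[(3R,4S)-6-hydroxy-3,4,5-trimethyl-8-oxo-4,8-dihydro-3H-isochromen-7-yl]ethyl]-6,8-dihydroxy-3,4,5-trimethylisochroman-1-one, via hydroxy aldehyde 18 (not isolated)
Conditions: HC(OEt)3 (5 equiv), TFA, CH2Cl2, 0 °C → rt; then H2O
Reagents that add atoms: triethyl orthoformate, CCOC(OCC)OCC
Why: Acid-promoted ortho-formylation of the resorcinol with the orthoformate should occur at its only free ring position (the lactone-bearing ring is fully substituted), and the aldehyde should cyclise with the (R)-carbinol and lose water to give the quinone methide without touching a stereocentre (the descriptor of the bridging carbon changes from S to R only because the priorities change).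

**Compound list**

1 | 1-bromo-3,5-dimethoxybenzene | COc1cc(Br)cc(OC)c1 | starting material
2 | (2S,3S)-2,3-dimethyloxirane ((2S,3S)-2,3-epoxybutane) | C[C@@H]1O[C@H]1C | starting material
3 | (3,5-dimethoxyphenyl)magnesium bromide | COc1cc(OC)cc([Mg]Br)c1 | intermediate (not isolated)
4 | (2S,3S)-3-(3,5-dimethoxyphenyl)butan-2-ol | C[C@H](O)[C@@H](C)c1cc(OC)cc(OC)c1 | intermediate
5 | (2S,3S)-3-(2,6-dibromo-3,5-dimethoxyphenyl)butan-2-ol | C[C@H](O)[C@@H](C)c1c(Br)c(OC)cc(OC)c1Br | intermediate
6 | lithium (2S,3S)-3-(2-bromo-6-lithio-3,5-dimethoxyphenyl)butan-2-olate | C[C@H](O[Li])[C@@H](C)c1c([Li])c(OC)cc(OC)c1Br | intermediate (not isolated)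
7 | lithium (2S,3S)-3-(2-bromo-3,5-dimethoxy-6-methylphenyl)butan-2-olate | C[C@H](O[Li])[C@@H](C)c1c(C)c(OC)cc(OC)c1Br | intermediate (not isolated)
8 | (2S,3S)-3-(2-bromo-3,5-dimethoxy-6-methylphenyl)butan-2-yl 4-methylbenzenesulfonate | C[C@H](OS(=O)(=O)c1ccc(C)cc1)[C@@H](C)c1c(C)c(OC)cc(OC)c1Br | intermediate
9 | [4,6-dimethoxy-3-methyl-2-[(2S,3S)-3-(tosyloxy)butan-2-yl]phenyl]lithium | C[C@H](OS(=O)(=O)c1ccc(C)cc1)[C@@H](C)c1c(C)c(OC)cc(OC)c1[Li] | intermediate (not isolated)
10 | lithium 4,6-dimethoxy-3-methyl-2-[(2S,3S)-3-(tosyloxy)butan-2-yl]benzoate | C[C@H](OS(=O)(=O)c1ccc(C)cc1)[C@@H](C)c1c(C)c(OC)cc(OC)c1C(=O)O[Li] | intermediate (not isolated)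
11 | (3R,4S)-6,8-dimethoxy-3,4,5-trimethylisochroman-1-one | COc1cc(OC)c(C)c2c1C(=O)O[C@H](C)[C@H]2C | intermediate
12 | (3R,4S)-6,8-dihydroxy-3,4,5-trimethylisochroman-1-one | Oc1cc(O)c(C)c2c1C(=O)O[C@H](C)[C@H]2C | intermediate
13 | (3R,4S)-7-acetyl-6,8-dihydroxy-3,4,5-trimethylisochroman-1-one | CC(=O)c1c(O)c(C)c2c(c1O)C(=O)O[C@H](C)[C@H]2C | intermediate
14 | (3R,4S)-6,8-dihydroxy-7-(1-hydroxyethyl)-3,4,5-trimethylisochroman-1-one (both carbinol epimers) | CC(O)c1c(O)c(C)c2c(c1O)C(=O)O[C@H](C)[C@H]2C | intermediate
15 | (2R,3S)-3-(3,5-dihydroxy-2-methylphenyl)butan-2-ol | C[C@@H](O)[C@@H](C)c1cc(O)cc(O)c1C | intermediate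
16 | (3R,4S)-7-ethylidene-8-hydroxy-3,4,5-trimethyl-3,4-dihydro-1H-isochromene-1,6(7H)-dione (alkene geometry not fixed) | CC=C1C(=O)C(C)=C2C(=C1O)C(=O)O[C@H](C)[C@H]2C | intermediate (not isolated)
17 | (3R,4S)-7-[(1S)-1-[2,6-dihydroxy-4-[(2S,3R)-3-hydroxybutan-2-yl]-3-methylphenyl]ethyl]-6,8-dihydroxy-3,4,5-trimethylisochroman-1-one | C[C@@H](O)[C@@H](C)c1cc(O)c([C@H](C)c2c(O)c(C)c3c(c2O)C(=O)O[C@H](C)[C@H]3C)c(O)c1C | intermediate
18 | 4,6-dihydroxy-2-[(2S,3R)-3-hydroxybutan-2-yl]-3-methyl-5-[(1S)-1-[(3R,4S)-6,8-dihydroxy-3,4,5-trimethyl-1-oxoisochroman-7-yl]ethyl]benzaldehyde | C[C@@H](O)[C@@H](C)c1c(C=O)c(O)c([C@H](C)c2c(O)c(C)c3c(c2O)C(=O)O[C@H](C)[C@H]3C)c(O)c1C | intermediate (not isolated)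
19 | dicitrinone H | CC1=C2C(=CO[C@H](C)[C@H]2C)C(=O)C([C@H](C)c2c(O)c(C)c3c(c2O)C(=O)O[C@H](C)[C@H]3C)=C1O | target

**Step count and risks**

Total step count: 10. Longest linear sequence: 9 steps (steps 1 to 7, then 9 and 10); step 8 is a one-step branch from 12.

Steps most likely to fail:

1. Step 9. Facial control at the bridging carbon may be poor (the quinone methide can form as two alkene isomers, and the two chiral partners may oppose the catalyst). Resorcinol 15 may also be attacked at its other free ring position or alkylated twice. The fallback sets out from 15 (and uses 14) and comes back to the route at 19, bypassing step 10.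
   - Resorcinol 15 is cyclised with dimethoxymethane and catalytic TsOH in MeOH (oxa-Pictet–Spengler reaction) to (3R,4S)-3,4,5-trimethylisochromane-6,8-diol F3, which ties up the competing ring position and leaves C7 as the only nucleophilic carbon.
   - F3 is coupled with 14 under the same phosphoric acid catalysis (enantiomer chosen for F4) to give (3R,4S)-7-[(1S)-1-[(3R,4S)-6,8-dihydroxy-3,4,5-trimethylisochroman-7-yl]ethyl]-6,8-dihydroxy-3,4,5-trimethylisochroman-1-one F4. If catalyst control is insufficient, diphenyl phosphate is used and the two epimers, which are diastereomers, are separated by chromatography.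
   - F4 is oxidised with DDQ in dioxane; hydride abstraction at C1 of the isochroman (alpha to the ring oxygen and para to the 6-hydroxyl group) should give the quinone methide 19 directly.

2. Step 4. The alkyllithium or the aryllithium may attack the sulfonate (at sulfur, or by C-alkylation to a benzocyclobutene), and the warmed carboxylate may eliminate instead of substituting. The fallback sets out from 5 and comes back at 11; it forms the same two bonds in separate operations and never exposes a sulfonate to an organolithium.
   - Step 3 is run without TsCl (n-BuLi, Me2SO4, then aq. NH4Cl) to give (2S,3S)-3-(2-bromo-3,5-dimethoxy-6-methylphenyl)butan-2-ol F1.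
   - F1 is treated with n-BuLi (2.1 equiv) and CO2 and acidified cold to give 2-[(2S,3S)-3-hydroxybutan-2-yl]-4,6-dimethoxy-3-methylbenzoic acid F2. This di-ortho-substituted benzoic acid should be slow to lactonise with retention through its acyl carbon.
   - Mitsunobu lactonisation of F2 (PPh3, diisopropyl azodicarboxylate, THF, 0 °C) closes O2–C3 with the same inversion and gives 11.

3. Step 7. The ketone may be over-reduced to the 7-ethyl compound through the quinone methide that the phenoxide-activated carbinol forms under the basic hydride conditions, and the labile carbinol may dehydrate and oligomerise on isolation. The fallback sets out from 12 and comes back at 17, bypassing steps 6 and 7.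
   - Lactone 12 is brominated at its only free position (NBS, MeCN) to (3R,4S)-7-bromo-6,8-dihydroxy-3,4,5-trimethylisochroman-1-one F5.
   - Suzuki–Miyaura coupling of F5 with potassium vinyltrifluoroborate (PdCl2(dppf), Et3N, n-PrOH, 80 °C) gives (3R,4S)-7-ethenyl-6,8-dihydroxy-3,4,5-trimethylisochroman-1-one F6.
   - Protonation of this ortho-hydroxystyrene by the chiral acid of step 9 (an N-triflyl phosphoramide of the same backbone if the phosphoric acid is too weak; in either case the enantiomer that favours 17) should give the same ion pair as 16, which 15 intercepts to give 17.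

Further compounds
F1 | step 4 | (2S,3S)-3-(2-bromo-3,5-dimethoxy-6-methylphenyl)butan-2-ol | C[C@H](O)[C@@H](C)c1c(C)c(OC)cc(OC)c1Br
F2 | step 4 | 2-[(2S,3S)-3-hydroxybutan-2-yl]-4,6-dimethoxy-3-methylbenzoic acid | C[C@H](O)[C@@H](C)c1c(C)c(OC)cc(OC)c1C(=O)O
F3 | step 9 | (3R,4S)-3,4,5-trimethylisochromane-6,8-diol | Oc1cc(O)c(C)c2c1CO[C@H](C)[C@H]2C
F4 | step 9 | (3R,4S)-7-[(1S)-1-[(3R,4S)-6,8-dihydroxy-3,4,5-trimethylisochroman-7-yl]ethyl]-6,8-dihydroxy-3,4,5-trimethylisochroman-1-one | Cc1c2c(CO[C@H](C)[C@H]2C)c(O)c([C@H](C)c2c(O)c(C)c3c(c2O)C(=O)O[C@H](C)[C@H]3C)c1O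
F5 | step 7 | (3R,4S)-7-bromo-6,8-dihydroxy-3,4,5-trimethylisochroman-1-one | Brc1c(O)c(C)c2c(c1O)C(=O)O[C@H](C)[C@H]2C
F6 | step 7 | (3R,4S)-7-ethenyl-6,8-dihydroxy-3,4,5-trimethylisochroman-1-one | C=Cc1c(O)c(C)c2c(c1O)C(=O)O[C@H](C)[C@H]2C
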